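## Retrosynthetic overview

1. Numbering used throughout: enone bridge C1(H)–C2(=O)–C3H=C4(CH3)–C5(H); C6 (quaternary, CH3) and C7 (H) are the one-carbon bridges between C1 and C5; C8(OAng)–C9H2–C10(OAng)–C11(CH3)(C12H2OAng) links C6 to C7. Ring A is the cyclobutane C1–C7–C5–C6, ring B the cyclohexenone C1–C2–C3–C4–C5–C6, ring C the cycloheptane C5–C6–C8–C9–C10–C11–C7.
2. Endgame: target 38 from triol 35 by two-stage angeloylation with angelic anhydride 36 (primary C12 hydroxyl first, then the two hindered secondary hydroxyls); the C4 methyl is added to the C4-unsubstituted enone 31 by conjugate methylation, bromination and dehydrobromination.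
3. Key disconnection: C1–C7 and C3=C4 are formed in one flask from the cycloheptene α-diazoketone 28. The carbene at C1 adds to the C5=C7 alkene to give a bicyclo[1.1.0]butane; Lewis acid-triggered strain release (C1–C5 cleavage, 1,2-hydride shift turning C4 into an aldehyde) and aldol condensation C3→C4 then close rings A and B together.
4. Enabling feature: ring A carries its two acyl carbons (C2, C4) on the 1,3-related carbons C1 and C5 and is spanned on the other diagonal (C6···C7) by ring C, so it is a wing-bridged bicyclobutane with the central C1–C5 bond cut; C6 is quaternary, so a carbene at C1 has no β-hydrogen and must add to the adjacent C5=C7 bond.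
5. Ring C is made first, by aldol condensation of an acyclic dialdehyde (C5=C7); the chain stereocentres come from Noyori hydrogenation (C10), two Fráter–Seebach quaternary alkylations (C11, C6) and an Evans aldol reaction (C8).

Key step: step 21

Remark: 4-methoxybenzyl chloromethyl ether and angelic anhydride are treated as purchasable; the provisional α-stereocentres of 4 and of 12/13 are erased by the following enolisation, so only the carbinol centres and the quaternary centres matter.

## Route

Step 1
Reactants: 1 methyl 5,5-dimethoxy-3-oxopentanoate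
Product: 2 methyl (3R)-3-hydroxy-5,5-dimethoxypentanoate
Conditions: RuCl2[(R)-BINAP] (0.5 mol %), H2 (50 atm), MeOH, 50 °C
Reagents that add atoms: none
Why: Noyori asymmetric hydrogenation of a β-keto ester; the (R)-BINAP ruthenium catalyst should deliver hydrogen to one face of the ketone and set the C10 carbinol as (R).

Step 2
Reactants: 2 methyl (3R)-3-hydroxy-5,5-dimethoxypentanoate
Product: 4 methyl (2R,3R)-3-hydroxy-5,5-dimethoxy-2-methylpentanoate, via dilithium alkoxide enolate 3 (not isolated)
Conditions: LiN(iPr)2 (2.2 equiv), THF, −78 → −20 °C; then MeI, DMPU, −78 → −20 °C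
Reagents that add atoms: iodomethane, CI
Why: Fráter–Seebach alkylation; the chelated alkoxide enolate should be methylated anti to the C10 oxygen (this centre is provisional).

Step 3
Reactants: 4 methyl (2R,3R)-3-hydroxy-5,5-dimethoxy-2-methylpentanoate
Product: 6 methyl (2R,3R)-3-hydroxy-5,5-dimethoxy-2-[(4-methoxybenzyloxy)methyl]-2-methylpentanoate, via dilithium alkoxide enolate 5 (not isolated)
Conditions: LiN(iPr)2 (2.3 equiv), THF/DMPU, −78 → −15 °C; then 4-methoxybenzyl chloromethyl ether, −78 → −20 °C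
Reagents that add atoms: 4-methoxybenzyl chloromethyl ether, COc1ccc(COCCl)cc1
Why: second Fráter–Seebach alkylation; the electrophile should again enter anti to the C10 alkoxide, so that C11 becomes quaternary with the C7 arm anti and the methyl group syn to the C10 oxygen, as the target requires.

Step 4
Reactants: 6 methyl (2R,3R)-3-hydroxy-5,5-dimethoxy-2-[(4-methoxybenzyloxy)methyl]-2-methylpentanoate
Product: 7 (2R,3R)-5,5-dimethoxy-2-[(4-methoxybenzyloxy)methyl]-2-methylpentane-1,3-diol
Conditions: LiAlH4, THF, 0 °C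
Reagents that add atoms: none
Why: hydride reduction of the hindered ester to the C12 primary alcohol; no stereocentre is touched.

Step 5
Reactants: 7 (2R,3R)-5,5-dimethoxy-2-[(4-methoxybenzyloxy)methyl]-2-methylpentane-1,3-diol
Product: 8 bis-TBS ether of diol 7 (C10-OTBS and C12-OTBS)
Conditions: TBSOTf (2.5 equiv), 2,6-lutidine, CH2Cl2, −78 → −20 °C
Reagents that add atoms: tert-butyldimethylsilyl trifluoromethanesulfonate, CC(C)(C)[Si](C)(C)OS(=O)(=O)C(F)(F)F
Why: silyl ether formation at both hydroxyls (the triflate is needed for the neopentyl secondary one); the low temperature should spare the dimethyl acetal.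

Step 6
Reactants: 8 bis-TBS ether of diol 7 (C10-OTBS and C12-OTBS)
Product: 9 C8 aldehyde (C10-OTBS, C12-OTBS, C7-OPMB)
Conditions: LiBF4, MeCN/H2O (50:1), 23 °C
Reagents that add atoms: water, O
Why: mild Lewis acid-assisted acetal hydrolysis that should leave the TBS and PMB ethers intact and free the C8 aldehyde.

Step 7
Reactants: 9 C8 aldehyde (C10-OTBS, C12-OTBS, C7-OPMB); 10 (4S)-4-benzyl-3-(pent-4-enoyl)-1,3-oxazolidin-2-one
Product: 12 Evans syn-aldol adduct (C8-OH), via Z-dibutylboron enolate 11 (not isolated)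
Conditions: 10, Bu2BOTf, Et3N, CH2Cl2, −78 → 0 °C; then 9, −78 → 0 °C; pH 7 buffer, MeOH, H2O2 work-up
Reagents that add atoms: none
Why: Evans syn-aldol reaction; the Z-boron enolate reacts through a closed chair transition state under auxiliary control and should set C8 as (R) (the α-allyl centre is provisional).

Step 8
Reactants: 12 Evans syn-aldol adduct (C8-OH)
Product: 13 methyl ester of aldol 12
Conditions: Sm(OTf)3 (10 mol %), MeOH, 23 °C
Reagents that add atoms: methanol, CO
Why: Lewis acid-catalysed transesterification of the N-acyl oxazolidinone, which should give the methyl ester without retro-aldol cleavage and return the auxiliary.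

Step 9
Reactants: 13 methyl ester of aldol 12
Product: 15 C6-quaternary ester (C6: CH3, allyl, CO2Me; C8-OH), via dilithium alkoxide enolate 14 (not isolated)
Conditions: LiN(iPr)2 (2.5 equiv), THF/DMPU, −78 → −20 °C; then MeI, −78 → −20 °C
Reagents that add atoms: iodomethane, CI
Why: Fráter–Seebach alkylation; enolisation erases the provisional α-centre and iodomethane should enter anti to the C8 alkoxide, giving the C6 quaternary centre with the allyl group syn to the C8 oxygen.

Step 10
Reactants: 15 C6-quaternary ester (C6: CH3, allyl, CO2Me; C8-OH)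
Product: 16 C8-O-TBS ether of 15
Conditions: TBSOTf, 2,6-lutidine, CH2Cl2, −40 → 0 °C
Reagents that add atoms: tert-butyldimethylsilyl trifluoromethanesulfonate, CC(C)(C)[Si](C)(C)OS(=O)(=O)C(F)(F)F
Why: silylation of the hindered C8 hydroxyl with the silyl triflate; no stereocentre is affected.

Step 11
Reactants: 16 C8-O-TBS ether of 15
Product: 17 C7 primary alcohol
Conditions: DDQ, CH2Cl2/pH 7 buffer, 0 °C
Reagents that add atoms: none
Why: oxidative cleavage of the PMB ether, which should free only the C7 hydroxyl.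

Step 12
Reactants: 17 C7 primary alcohol
Product: 18 C7 aldehyde
Conditions: Dess–Martin periodinane, NaHCO3, CH2Cl2, 23 °C
Reagents that add atoms: none
Why: Dess–Martin oxidation to the neopentyl, non-enolisable C7 aldehyde.

Step 13
Reactants: 18 C7 aldehyde
Product: 19 C4,C7-dialdehyde
Conditions: OsO4 (2 mol %), NaIO4, 2,6-lutidine, dioxane/H2O, 23 °C
Reagents that add atoms: sodium periodate, [Na+].[O-]I(=O)(=O)=O
Why: Lemieux–Johnson cleavage of the terminal alkene gives the C4 aldehyde, the only enolisable carbonyl group of the dialdehyde.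

Step 14
Reactants: 19 C4,C7-dialdehyde
Product: 21 ring C enal (C5=C7, C4 aldehyde on C5), via ring C aldol 20 (not isolated)
Conditions: Bn2NH·CF3CO2H (20 mol %), benzene, 50 °C
Reagents that add atoms: none
Why: amine salt-mediated intramolecular aldol condensation (enamine of the CH2CHO arm, 7-(enolexo)-exo-trig addition to the C7 aldehyde, then dehydration), helped by the two quaternary centres; it should close ring C without creating a stereocentre.

Step 15
Reactants: 21 ring C enal (C5=C7, C4 aldehyde on C5)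
Product: 22 allylic alcohol (C4-OH)
Conditions: NaBH4, CeCl3·7H2O, MeOH, −40 °C
Reagents that add atoms: none
Why: Luche 1,2-reduction of the enal; the hindered methyl ester should not react.

Step 16
Reactants: 22 allylic alcohol (C4-OH)
Product: 23 C4-O-TES ether
Conditions: Et3SiCl, imidazole, CH2Cl2, 0 °C
Reagents that add atoms: chlorotriethylsilane, CC[Si](Cl)(CC)CC
Why: silylation of the primary allylic alcohol; the triethylsilyl ether later serves as hydride donor site and silyl shuttle.

Step 17
Reactants: 23 C4-O-TES ether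
Product: 24 C1 primary alcohol
Conditions: LiAlH4, Et2O, 0 → 23 °C
Reagents that add atoms: none
Why: hydride reduction of the hindered methyl ester at C1; silyl ethers and the trisubstituted alkene should survive.

Step 18
Reactants: 24 C1 primary alcohol
Product: 25 C1 aldehyde
Conditions: Dess–Martin periodinane, NaHCO3, CH2Cl2, 23 °C
Reagents that add atoms: none
Why: Dess–Martin oxidation to the neopentyl aldehyde, which cannot enolise or epimerise.

Step 19
Reactants: 25 C1 aldehyde
Product: 26 C1 hydrazone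
Conditions: N2H4·H2O (10 equiv), EtOH, 23 °C
Reagents that add atoms: hydrazine, NN
Why: hydrazone formation; the excess of hydrazine should suppress azine formation.

Step 20
Reactants: 26 C1 hydrazone
Product: 28 α-diazoketone (C1 diazo, C2 acetyl), via C1 diazoalkane 27 (not isolated)
Conditions: MnO2, CH2Cl2, −10 °C, cold filtration; then AcCl, CaO, Et2O, −20 → 0 °C
Reagents that add atoms: acetyl chloride, CC(=O)Cl
Why: dehydrogenation of the hydrazone to the diazoalkane and its C-acylation by the acid chloride (Arndt–Eistert-type acylation of a diazoalkane) with CaO as HCl trap; the quaternary C6 neighbour disfavours substitution or elimination at the diazonium stage.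

Step 21
Reactants: 28 α-diazoketone (C1 diazo, C2 acetyl)
Product: 31 tricyclic C4-unsubstituted enone (tris-TBS), via bicyclo[1.1.0]butane 29 (not isolated), via cis keto aldehyde 30 (not isolated)
Conditions: Rh2(OAc)4 (1 mol %), CH2Cl2, 0 → 23 °C, slow addition; then TMSOTf (10 mol %), −78 → 0 °C, same flask
Reagents that add atoms: none
Why: Proposed new method: the dirhodium carbene at C1 cannot undergo a 1,2-hydride shift because C6 is quaternary, so it adds to the flanking C5=C7 bond and forms C1–C7 and C1–C5, giving the wing-bridged bicyclobutane 29; the closest known reaction is the dirhodium-catalysed intramolecular bicyclobutanation of 2-diazopent-4-enoates. TMSOTf then silylates the C2 ketone and the strained C1–C5 bond ionises, as in the known Lewis acid activation of acyl bicyclobutanes, to a C2 enol silane and a cyclobutyl cation at C5; this cation is quenched by a semipinacol-type 1,2-hydride shift from the CH2OSiEt3 carbon, so that C4 becomes an aldehyde (30, held as its enol silane) and silyl triflate is regenerated. After acid-mediated transposition of the enol silane to C3, ring B closes by a 6-(enolexo)-exo-trig Mukaiyama aldol addition to C4 and loss of silanol gives the C3=C4 enone, while ring A is what remains of the bicyclobutane (closed by the 3-exo carbene addition) after central-bond cleavage. The new centres C1, C5 and C7 are dictated by C6: the carbene can only reach the alkene face on which it is tethered, ring C has to stay as the endo bridge, and C1 and C5 can equilibrate through their enol forms to the cis diacyl arrangement, the only one that can cyclise. The step needs cyclopropanation to outrun C–H insertion and Wolff rearrangement (served by the adjacent trisubstituted alkene and the absence of free hydroxyls), and it needs a single aldol direction (secured because C4 is an aldehyde whose only α-carbon, C5, cannot reach C2, so only the C2 methyl ketone can be the donor). The strain released from the bicyclobutane pays for the strained bicyclo[3.1.1]heptenone, and the enol π-system at C5 is orthogonal to the ring A bonds, which should block retro-Michael opening.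

Step 22
Reactants: 31 tricyclic C4-unsubstituted enone (tris-TBS)
Product: 33 C3-bromo C4-methyl ketone, via TMS enol ether 32 (not isolated)
Conditions: MeMgBr, CuBr·SMe2 (10 mol %), TMSCl, THF, −78 °C; then NBS, −78 → 0 °C
Reagents that add atoms: methylmagnesium bromide, C[Mg]Br; N-bromosuccinimide, O=C1CCC(=O)N1Br
Why: copper-catalysed conjugate addition of the methyl Grignard reagent with silyl trapping, then bromination of the enol silane; both reagents should approach the enone bridge from the side of the C7–H bridge, away from the C6 methyl group.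

Step 23
Reactants: 33 C3-bromo C4-methyl ketone
Product: 34 tris-TBS ether of the target triol (C4-methyl enone)
Conditions: Li2CO3, LiBr, DMF, 120 °C
Reagents that add atoms: none
Why: dehydrobromination of the α-bromo ketone, which should restore the C3=C4 bond now carrying the C4 methyl; C1 is a bridgehead and cannot enolise.

Step 24
Reactants: 34 tris-TBS ether of the target triol (C4-methyl enone)
Product: 35 triol
Conditions: HF·pyridine, pyridine, THF, 0 → 23 °C
Reagents that add atoms: none
Why: fluoride-mediated cleavage of the three TBS ethers under buffered conditions that should not affect the enone or ring A.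

Step 25
Reactants: 35 triol; 36 angelic anhydride
Product: 37 C12 mono-angelate (C8-OH and C10-OH free)
Conditions: LiN(SiMe3)2 (1.0 equiv), THF, −78 °C; then 36 (1.05 equiv), −78 → −30 °C
Reagents that add atoms: none
Why: acylation of a lithium alkoxide by a carboxylic anhydride; proton exchange among the hydroxyls is fast and the primary C12 alkoxide should be acylated well before the two neopentyl secondary ones, while the absence of a nucleophilic catalyst should keep the Z geometry of the angeloyl group; no stereocentre is touched.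

Step 26
Reactants: 37 C12 mono-angelate (C8-OH and C10-OH free); 36 angelic anhydride
Product: 38 target, tris-angelate CNP0266467.1
Conditions: LiN(SiMe3)2 (2.1 equiv), THF, −78 °C; then 36 (3 equiv), −78 → 10 °C
Reagents that add atoms: none
Why: stereoconservative angeloylation of the two hindered secondary lithium alkoxides with excess anhydride (alkoxide acylation without nucleophilic catalyst or acid, so the Z geometry should be kept); an acyl shift from C12 to C10 under the basic conditions would be of no consequence because every hydroxyl ends up as the same ester, and no stereocentre is touched.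

## Compound list

1 | methyl 5,5-dimethoxy-3-oxopentanoate | COC(=O)CC(=O)CC(OC)OC | starting material
2 | methyl (3R)-3-hydroxy-5,5-dimethoxypentanoate | COC(=O)C[C@H](O)CC(OC)OC | intermediate
3 | dilithium alkoxide enolate of 2 | [Li+].[Li+].CO/C([O-])=C/[C@H]([O-])CC(OC)OC | intermediate
4 | methyl (2R,3R)-3-hydroxy-5,5-dimethoxy-2-methylpentanoate | COC(=O)[C@H](C)[C@H](O)CC(OC)OC | intermediate
5 | dilithium alkoxide enolate of 4 | [Li+].[Li+].CO/C([O-])=C(\C)[C@H]([O-])CC(OC)OC | intermediate
6 | methyl (2R,3R)-3-hydroxy-5,5-dimethoxy-2-[(4-methoxybenzyloxy)methyl]-2-methylpentanoate | COC(=O)[C@](C)(COCc1ccc(OC)cc1)[C@H](O)CC(OC)OC | intermediate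
7 | (2R,3R)-5,5-dimethoxy-2-[(4-methoxybenzyloxy)methyl]-2-methylpentane-1,3-diol | OC[C@](C)(COCc1ccc(OC)cc1)[C@H](O)CC(OC)OC | intermediate
8 | bis-TBS ether of diol 7 (C10-OTBS, C12-OTBS, C7-OPMB, C8 dimethyl acetal) | CC(C)(C)[Si](C)(C)OC[C@](C)(COCc1ccc(OC)cc1)[C@H](O[Si](C)(C)C(C)(C)C)CC(OC)OC | intermediate
9 | C8 aldehyde (C10-OTBS, C12-OTBS, C7-OPMB) | CC(C)(C)[Si](C)(C)OC[C@](C)(COCc1ccc(OC)cc1)[C@H](O[Si](C)(C)C(C)(C)C)CC=O | intermediate
10 | (4S)-4-benzyl-3-(pent-4-enoyl)-1,3-oxazolidin-2-one | C=CCCC(=O)N1[C@@H](Cc2ccccc2)COC1=O | starting material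
11 | Z-dibutylboron enolate of 10 | C=CC/C=C(\OB(CCCC)CCCC)N1[C@@H](Cc2ccccc2)COC1=O | intermediate
12 | Evans syn-aldol adduct (C8-OH; C6 bearing allyl and the acyl oxazolidinone) | CC(C)(C)[Si](C)(C)OC[C@](C)(COCc1ccc(OC)cc1)[C@H](O[Si](C)(C)C(C)(C)C)C[C@@H](O)[C@H](CC=C)C(=O)N1[C@@H](Cc2ccccc2)COC1=O | intermediate
13 | methyl ester of aldol 12 | CC(C)(C)[Si](C)(C)OC[C@](C)(COCc1ccc(OC)cc1)[C@H](O[Si](C)(C)C(C)(C)C)C[C@@H](O)[C@H](CC=C)C(=O)OC | intermediate
14 | dilithium alkoxide enolate of 13 | [Li+].[Li+].CC(C)(C)[Si](C)(C)OC[C@](C)(COCc1ccc(OC)cc1)[C@H](O[Si](C)(C)C(C)(C)C)C[C@@H]([O-])/C(CC=C)=C(\[O-])OC | intermediate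
15 | C6-quaternary ester (C6: CH3, allyl, CO2Me; C8-OH) | CC(C)(C)[Si](C)(C)OC[C@](C)(COCc1ccc(OC)cc1)[C@H](O[Si](C)(C)C(C)(C)C)C[C@@H](O)[C@](C)(CC=C)C(=O)OC | intermediate
16 | C8-O-TBS ether of 15 | CC(C)(C)[Si](C)(C)OC[C@](C)(COCc1ccc(OC)cc1)[C@H](O[Si](C)(C)C(C)(C)C)C[C@@H](O[Si](C)(C)C(C)(C)C)[C@](C)(CC=C)C(=O)OC | intermediate
17 | C7 primary alcohol | CC(C)(C)[Si](C)(C)OC[C@](C)(CO)[C@H](O[Si](C)(C)C(C)(C)C)C[C@@H](O[Si](C)(C)C(C)(C)C)[C@](C)(CC=C)C(=O)OC | intermediate
18 | C7 aldehyde | CC(C)(C)[Si](C)(C)OC[C@](C)(C=O)[C@H](O[Si](C)(C)C(C)(C)C)C[C@@H](O[Si](C)(C)C(C)(C)C)[C@](C)(CC=C)C(=O)OC | intermediate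
19 | C4,C7-dialdehyde | CC(C)(C)[Si](C)(C)OC[C@](C)(C=O)[C@H](O[Si](C)(C)C(C)(C)C)C[C@@H](O[Si](C)(C)C(C)(C)C)[C@](C)(CC=O)C(=O)OC | intermediate
20 | ring C aldol (β-hydroxy aldehyde, epimer mixture at C5 and C7) | O=CC1C(O)[C@@](C)(CO[Si](C)(C)C(C)(C)C)[C@H](O[Si](C)(C)C(C)(C)C)C[C@@H](O[Si](C)(C)C(C)(C)C)[C@@]1(C)C(=O)OC | intermediate
21 | ring C enal (C5=C7, C4 aldehyde on C5) | O=CC1=C[C@@](C)(CO[Si](C)(C)C(C)(C)C)[C@H](O[Si](C)(C)C(C)(C)C)C[C@@H](O[Si](C)(C)C(C)(C)C)[C@@]1(C)C(=O)OC | intermediate
22 | allylic alcohol (C4-OH) | OCC1=C[C@@](C)(CO[Si](C)(C)C(C)(C)C)[C@H](O[Si](C)(C)C(C)(C)C)C[C@@H](O[Si](C)(C)C(C)(C)C)[C@@]1(C)C(=O)OC | intermediate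
23 | C4-O-TES ether | CC[Si](CC)(CC)OCC1=C[C@@](C)(CO[Si](C)(C)C(C)(C)C)[C@H](O[Si](C)(C)C(C)(C)C)C[C@@H](O[Si](C)(C)C(C)(C)C)[C@@]1(C)C(=O)OC | intermediate
24 | C1 primary alcohol | CC[Si](CC)(CC)OCC1=C[C@@](C)(CO[Si](C)(C)C(C)(C)C)[C@H](O[Si](C)(C)C(C)(C)C)C[C@@H](O[Si](C)(C)C(C)(C)C)[C@@]1(C)CO | intermediate
25 | C1 aldehyde | CC[Si](CC)(CC)OCC1=C[C@@](C)(CO[Si](C)(C)C(C)(C)C)[C@H](O[Si](C)(C)C(C)(C)C)C[C@@H](O[Si](C)(C)C(C)(C)C)[C@@]1(C)C=O | intermediate
26 | C1 hydrazone | CC[Si](CC)(CC)OCC1=C[C@@](C)(CO[Si](C)(C)C(C)(C)C)[C@H](O[Si](C)(C)C(C)(C)C)C[C@@H](O[Si](C)(C)C(C)(C)C)[C@@]1(C)/C=N/N | intermediate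
27 | C1 diazoalkane | CC[Si](CC)(CC)OCC1=C[C@@](C)(CO[Si](C)(C)C(C)(C)C)[C@H](O[Si](C)(C)C(C)(C)C)C[C@@H](O[Si](C)(C)C(C)(C)C)[C@@]1(C)C=[N+]=[N-] | intermediate
28 | α-diazoketone (C1 diazo, C2 acetyl) | CC[Si](CC)(CC)OCC1=C[C@@](C)(CO[Si](C)(C)C(C)(C)C)[C@H](O[Si](C)(C)C(C)(C)C)C[C@@H](O[Si](C)(C)C(C)(C)C)[C@@]1(C)C(=[N+]=[N-])C(C)=O | intermediate
29 | bicyclo[1.1.0]butane (central bond C1–C5; wings C6 and C7 bridged by C8–C11; C2 acetyl; C4H2OTES) | CC(=O)[C@]12[C@@H]3[C@@]1(CO[Si](CC)(CC)CC)[C@@]2(C)[C@H](O[Si](C)(C)C(C)(C)C)C[C@@H](O[Si](C)(C)C(C)(C)C)[C@]3(C)CO[Si](C)(C)C(C)(C)C | intermediate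
30 | cis keto aldehyde (ring A with acetyl on C1 and CHO on C5) | CC(=O)[C@@H]1[C@@H]2[C@H](C=O)[C@@]1(C)[C@H](O[Si](C)(C)C(C)(C)C)C[C@@H](O[Si](C)(C)C(C)(C)C)[C@]2(C)CO[Si](C)(C)C(C)(C)C | intermediate
31 | tricyclic C4-unsubstituted enone (tris-TBS) | CC(C)(C)[Si](C)(C)OC[C@]1(C)[C@@H]2[C@H]3C(=O)C=C[C@@H]2[C@@]3(C)[C@H](O[Si](C)(C)C(C)(C)C)C[C@H]1O[Si](C)(C)C(C)(C)C | intermediate
32 | TMS enol ether of the C4-methyl ketone | CC(C)(C)[Si](C)(C)OC[C@]1(C)[C@@H]2[C@H]3C(O[Si](C)(C)C)=C[C@@H](C)[C@@H]2[C@@]3(C)[C@H](O[Si](C)(C)C(C)(C)C)C[C@H]1O[Si](C)(C)C(C)(C)C | intermediate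
33 | C3-bromo C4-methyl ketone (Br and CH3 on the face toward C7) | CC(C)(C)[Si](C)(C)OC[C@]1(C)[C@@H]2[C@H]3C(=O)[C@@H](Br)[C@@H](C)[C@@H]2[C@@]3(C)[C@H](O[Si](C)(C)C(C)(C)C)C[C@H]1O[Si](C)(C)C(C)(C)C | intermediate
34 | tris-TBS ether of the target triol (C4-methyl enone) | CC(C)(C)[Si](C)(C)OC[C@]1(C)[C@@H]2[C@H]3C(=O)C=C(C)[C@@H]2[C@@]3(C)[C@H](O[Si](C)(C)C(C)(C)C)C[C@H]1O[Si](C)(C)C(C)(C)C | intermediate
35 | triol (C8-OH, C10-OH, C12-OH) | OC[C@]1(C)[C@@H]2[C@H]3C(=O)C=C(C)[C@@H]2[C@@]3(C)[C@H](O)C[C@H]1O | intermediate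
36 | angelic anhydride, (Z)-2-methylbut-2-enoic anhydride | C/C=C(/C)C(=O)OC(=O)/C(C)=C\C | starting material
37 | C12 mono-angelate (C8-OH and C10-OH free) | C/C=C(/C)C(=O)OC[C@]1(C)[C@@H]2[C@H]3C(=O)C=C(C)[C@@H]2[C@@]3(C)[C@H](O)C[C@H]1O | intermediate
38 | CNP0266467.1, tris-angelate | C/C=C(/C)C(=O)OC[C@]1(C)[C@@H]2[C@H]3C(=O)C=C(C)[C@@H]2[C@@]3(C)[C@H](OC(=O)/C(C)=C\C)C[C@H]1OC(=O)/C(C)=C\C | target

## Step count and risks

Total step count: 26. Longest linear sequence: 26 steps (1 → 38).

Step 21 (Proposed new method). The carbene may insert into a C–H bond next to a silyloxy group or undergo Wolff rearrangement instead of cyclopropanating; the cation at C5 may lose a ring proton instead of accepting the hydride; the enol silane may fail to transpose to C3. The fallback uses known chemistry, sets out from 28 and returns at 31. The dirhodium stage is run alone and bicyclobutane 29 is isolated. SmI2 (THF/t-BuOH, −78 °C) opens the central bond by ketyl fragmentation, the known behaviour of strained α-keto C–C bonds, to give the cyclobutyl methyl ketone F1. Buffered TBAF/AcOH removes the primary triethylsilyl group to give alcohol F2. Dess–Martin oxidation gives keto aldehyde 30, now isolated, and Bn2NH·CF3CO2H closes ring B by aldol condensation to 31.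

Step 20. The hindered, non-stabilised diazoalkane may lose nitrogen or be protonated before it is acylated, and O-acylation or ketene formation may compete. The fallback sets out from 25 and returns at 28. Wittig methoxymethylenation (Ph3P=CHOMe) gives enol ether F3. Hg(OAc)2-assisted hydrolysis gives the homologous aldehyde F4, whose only α-carbon is C1. Stork enamine acylation (pyrrolidine; AcCl; buffered hydrolysis) gives the formyl ketone F5, and Regitz deformylative diazo transfer (MsN3, Et3N) gives 28.

Step 26. Acylation of the two neopentyl-type secondary alkoxides may stall, the base may instead deprotonate the C4 methyl group of the enone, and prolonged warming may isomerise angelate to tiglate. The fallback sets out from 37 and returns at 38. Esterification of both secondary hydroxyls with 2-[bis(2-methylphenoxy)phosphoryl]propanoic acid (DCC, DMAP cat., CH2Cl2, 0 → 23 °C) gives the bis(phosphonopropanoate) F6. A Z-selective Horner–Wadsworth–Emmons olefination with acetaldehyde (NaH, THF, −78 °C) then builds the two remaining angelate double bonds on the molecule and gives 38.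

Further compounds
F1 | step 21 | cyclobutyl methyl ketone (acetyl on C1, CH2OTES on C5, cis) | CC(=O)[C@@H]1[C@@H]2[C@H](CO[Si](CC)(CC)CC)[C@@]1(C)[C@H](O[Si](C)(C)C(C)(C)C)C[C@@H](O[Si](C)(C)C(C)(C)C)[C@]2(C)CO[Si](C)(C)C(C)(C)C
F2 | step 21 | primary alcohol of F1 (CH2OH on C5) | CC(=O)[C@@H]1[C@@H]2[C@H](CO)[C@@]1(C)[C@H](O[Si](C)(C)C(C)(C)C)C[C@@H](O[Si](C)(C)C(C)(C)C)[C@]2(C)CO[Si](C)(C)C(C)(C)C
F3 | step 20 | methyl enol ether from 25 (E/Z mixture) | CC[Si](CC)(CC)OCC1=C[C@@](C)(CO[Si](C)(C)C(C)(C)C)[C@H](O[Si](C)(C)C(C)(C)C)C[C@@H](O[Si](C)(C)C(C)(C)C)[C@@]1(C)C=COC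
F4 | step 20 | homologous aldehyde (C6–C1H2–CHO) | CC[Si](CC)(CC)OCC1=C[C@@](C)(CO[Si](C)(C)C(C)(C)C)[C@H](O[Si](C)(C)C(C)(C)C)C[C@@H](O[Si](C)(C)C(C)(C)C)[C@@]1(C)CC=O
F5 | step 20 | formyl ketone (C1 bearing CHO and acetyl, epimer/enol mixture) | CC[Si](CC)(CC)OCC1=C[C@@](C)(CO[Si](C)(C)C(C)(C)C)[C@H](O[Si](C)(C)C(C)(C)C)C[C@@H](O[Si](C)(C)C(C)(C)C)[C@@]1(C)C(C=O)C(C)=O
F6 | step 26 | bis[2-(bis(2-methylphenoxy)phosphoryl)propanoate] of mono-angelate 37 at C8 and C10 (epimer mixture at the phosphonate carbons) | C/C=C(/C)C(=O)OC[C@]1(C)[C@@H]2[C@H]3C(=O)C=C(C)[C@@H]2[C@@]3(C)[C@H](OC(=O)C(C)P(=O)(Oc4ccccc4C)Oc4ccccc4C)C[C@H]1OC(=O)C(C)P(=O)(Oc4ccccc4C)Oc4ccccc4C
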